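**Plan**

1. Numbering used throughout: ring C1 (bears the side chain), C2 (O-tiglate), C3 (C=O), C4 (methyl), C5 (epoxide CH), C6 (CH2); chain C7(=C12H2)–C8(=O)–C9=C10–C11(Me)2OOH.
2. Retrosynthetic cuts, in order: the hydroperoxide mask; C9=C10 (cross-metathesis); C7–C8 and C8–C9 (CO insertion at a C7 enol triflate); the epoxide C–O bonds; the tiglate acyl–O bond; then, after re-tying the C2 oxygen to C5 as an ether bridge, C1–C2 and C5–C6 together ([4+2] of 3-methylfuran with an acrylate).
3. Enabling feature: in ring C1–C6 the oxygens on C2 and C5 stand 1,4 across the C3–C4(methyl) unit and C2–O is trans to the carbon substituent on C1. Joined through one oxygen they form the 7-oxabicyclo[2.2.1]heptene that 3-methylfuran gives in an endo cycloaddition.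
4. Forward: the carbocycle closes first as the oxanorbornene; the ester becomes the C7 enol triflate; hydroboration/oxidation sets the C3 ketone; β-elimination opens the bridge at C5 to the C2-hydroxy enone; tigloylation, reduction, epoxidation and reoxidation finish the ring; C8–C11 are then joined by carbonylative Stille coupling and cross-metathesis, and the hydroperoxide is unmasked last.
5. Stereochemistry: C1 and C2 come from the catalyst-controlled endo cycloaddition (the C2–O bond is never broken); C4 and C5 come from peracid delivery by a temporary C3–OH that axial hydride addition places trans to the tiglate; E-C9=C10 comes from metathesis and the tiglate geometry from the reagent.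

Key step: step 1

Assumption: the (S)-diphenylprolinol-derived B-o-tolyl oxazaborolidinium triflimide is taken to give adduct 3; should the first adduct prove antipodal, the equally accessible (R)-prolinol-derived catalyst is used and nothing else changes.

**Step 1**
Reactants: 1 3-methylfuran; 2 2,2,2-trifluoroethyl acrylate
Product: 3 2,2,2-trifluoroethyl (1R,2R,4R)-5-methyl-7-oxabicyclo[2.2.1]hept-5-ene-2-carboxylate (endo ester)
Conditions: (S)-diphenylprolinol B-o-tolyl oxazaborolidine·Tf2NH (15 mol %), 1 (3 equiv), CH2Cl2, −78 °C; Et3N quench at −78 °C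
Reagents that add atoms: none
Why: The boron of the oxazaborolidinium ion binds the acrylate carbonyl, lowers its LUMO and leaves one face of the s-trans enoate open, and 3-methylfuran adds in a concerted, asynchronous, suprafacial [4+2] process in which furan C2 (the α-carbon next to the methyl, largest HOMO coefficient) bonds first to the acrylate β-carbon (C5–C6) and furan C5 to the α-carbon (C1–C2). The closest known reaction type is the oxazaborolidinium-catalysed endo Diels–Alder reaction of furan with 2,2,2-trifluoroethyl acrylate. The six-membered carbocycle C1–C6 closes by intermolecular cycloaddition across the furan 2,5-positions, which turns the furan oxygen into the one-atom bridge of a 7-oxabicyclo[2.2.1]heptene. C1 is fixed by the catalyst-selected enantioface of the dienophile, and C2 and C5 follow from suprafacial addition through the endo transition state, which puts the bridge oxygen on C2 anti to the ester on C1. The step needs para-type regiochemistry, endo topology and one enantioface: the 3-methyl group polarises the diene toward the wanted regioisomer, and the low temperature with a cold amine quench keeps the kinetic endo adduct from cycloreversion and exo equilibration.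

**Step 2**
Reactants: 3 2,2,2-trifluoroethyl (1R,2R,4R)-5-methyl-7-oxabicyclo[2.2.1]hept-5-ene-2-carboxylate
Product: 5 1-[(1R,2R,4R)-5-methyl-7-oxabicyclo[2.2.1]hept-5-en-2-yl]ethan-1-one (endo acetyl), via Weinreb amide 4 (not isolated)
Conditions: MeNH(OMe)·HCl (1.5 equiv), i-PrMgCl (3.0 equiv), THF, −20 °C; then MeMgBr, −20 → 0 °C; aq NH4Cl
Reagents that add atoms: methylmagnesium bromide, C[Mg]Br
Why: The chloromagnesium amide of N,O-dimethylhydroxylamine aminolyses the activated trifluoroethyl ester to amide 4, whose chelated tetrahedral adduct with MeMgBr releases the ketone only on work-up (Weinreb ketone synthesis), while the low temperature prevents C1 enolisation (which would open the bridge or epimerise the endo centre) and cycloreversion.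

**Step 3**
Reactants: 5 1-[(1R,2R,4R)-5-methyl-7-oxabicyclo[2.2.1]hept-5-en-2-yl]ethan-1-one
Product: 7 1-[(1R,2R,4R)-5-methyl-7-oxabicyclo[2.2.1]hept-5-en-2-yl]ethenyl trifluoromethanesulfonate, via potassium enolate 6 (not isolated)
Conditions: KHMDS, THF, −78 °C; then PhNTf2, −78 → −40 °C
Reagents that add atoms: N-phenyl-bis(trifluoromethanesulfonimide), O=S(=O)(N(c1ccccc1)S(=O)(=O)C(F)(F)F)C(F)(F)F
Why: Kinetic deprotonation at the methyl group by the hindered base and O-sulfonylation of the terminal enolate (enol triflate formation) mask the carbonyl as the C7 handle for later CO insertion; C1 is not deprotonated, so its configuration and the bridge stay intact.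

**Step 4**
Reactants: 7 1-[(1R,2R,4R)-5-methyl-7-oxabicyclo[2.2.1]hept-5-en-2-yl]ethenyl trifluoromethanesulfonate
Product: 9 1-[(1S,2R,4R,5R,6R)-6-hydroxy-5-methyl-7-oxabicyclo[2.2.1]heptan-2-yl]ethenyl trifluoromethanesulfonate (6-exo-OH, 5-endo-CH3), via alkylborane 8 (not isolated)
Conditions: BH3·THF (1.0 equiv), THF, 0 °C; then 30% H2O2, aq NaHCO3, 0 °C → rt
Reagents that add atoms: hydrogen peroxide, OO
Why: Hydroboration–oxidation: the borane adds syn from the exo face to the strained, electron-rich ring alkene with boron on the unsubstituted carbon (the triflate-deactivated vinyl group reacts far more slowly), and oxidation with retention gives the exo C3 alcohol; the C3 and C4 centres formed here are both erased in steps 5 and 6.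

**Step 5**
Reactants: 9 1-[(1S,2R,4R,5R,6R)-6-hydroxy-5-methyl-7-oxabicyclo[2.2.1]heptan-2-yl]ethenyl trifluoromethanesulfonate
Product: 10 1-[(1S,2R,4R,5S)-5-methyl-6-oxo-7-oxabicyclo[2.2.1]heptan-2-yl]ethenyl trifluoromethanesulfonate
Conditions: Dess–Martin periodinane, NaHCO3, CH2Cl2, 0 °C → rt
Reagents that add atoms: none
Why: Dess–Martin oxidation of the secondary alcohol under buffered neutral conditions gives the bridged C3 ketone without touching the enol triflate.

**Step 6**
Reactants: 10 1-[(1S,2R,4R,5S)-5-methyl-6-oxo-7-oxabicyclo[2.2.1]heptan-2-yl]ethenyl trifluoromethanesulfonate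
Product: 13 1-[(1R,6S)-6-hydroxy-4-methyl-5-oxocyclohex-3-en-1-yl]ethenyl trifluoromethanesulfonate, via silyl enol ether 11 (not isolated), via TMS ether 12 (not isolated)
Conditions: TMSOTf (1.3 equiv), Et3N (2 equiv), CH2Cl2, −20 → 0 °C; then 1 M HCl, THF, 0 °C
Reagents that add atoms: none
Why: Soft enolisation can occur only toward C4 (C2 is a bridgehead), and the silyl enol ether expels the silyl-triflate-activated bridge oxygen from C5 (β-elimination, the known opening of 7-oxabicyclo[2.2.1]heptan-2-ones to 6-silyloxycyclohex-2-enones), after which dilute acid removes the O-silyl group; the C2–O bond is never broken, so C2 keeps its configuration trans to C1.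

**Step 7**
Reactants: 13 1-[(1R,6S)-6-hydroxy-4-methyl-5-oxocyclohex-3-en-1-yl]ethenyl trifluoromethanesulfonate; 14 tigloyl chloride
Product: 15 (1S,6R)-3-methyl-2-oxo-6-{1-[(trifluoromethanesulfonyl)oxy]ethenyl}cyclohex-3-en-1-yl (2E)-2-methylbut-2-enoate
Conditions: pyridine, DMAP (cat.), CH2Cl2, 0 °C → rt
Reagents that add atoms: none
Why: DMAP-catalysed acylation of the secondary α-ketol by the acid chloride (esterification), run with pyridine instead of a trialkylamine so that the acid chloride is not deconjugated through a vinylketene and the E geometry of 14 is carried over unchanged.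

**Step 8**
Reactants: 15 (1S,6R)-3-methyl-2-oxo-6-{1-[(trifluoromethanesulfonyl)oxy]ethenyl}cyclohex-3-en-1-yl (2E)-2-methylbut-2-enoate
Product: 16 (1S,2S,6R)-2-hydroxy-3-methyl-6-{1-[(trifluoromethanesulfonyl)oxy]ethenyl}cyclohex-3-en-1-yl (2E)-2-methylbut-2-enoate
Conditions: NaBH4, CeCl3·7H2O, MeOH, −78 °C; AcOH quench
Reagents that add atoms: none
Why: Luche reduction: the cerium-modified borohydride adds 1,2 and axially to the half-chair in which the C1 and C2 substituents are equatorial, which should give the equatorial C3 alcohol trans to the tiglate and cis to the C1 group (the carvone-to-cis-carveol pattern), while the low temperature and acidic quench suppress acyl transfer.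

**Step 9**
Reactants: 16 (1S,2S,6R)-2-hydroxy-3-methyl-6-{1-[(trifluoromethanesulfonyl)oxy]ethenyl}cyclohex-3-en-1-yl (2E)-2-methylbut-2-enoate
Product: 17 (1R,2R,3S,4R,6S)-2-hydroxy-1-methyl-4-{1-[(trifluoromethanesulfonyl)oxy]ethenyl}-7-oxabicyclo[4.1.0]heptan-3-yl (2E)-2-methylbut-2-enoate
Conditions: mCPBA, NaHCO3, CH2Cl2, 0 °C
Reagents that add atoms: 3-chloroperbenzoic acid, OOC(=O)c1cccc(Cl)c1
Why: Hydroxyl-directed peracid epoxidation: the pseudo-equatorial allylic OH hydrogen-bonds the peracid and delivers oxygen to its own face of the electron-rich trisubstituted C4=C5 bond, which sets C4 and C5 cis to C3–OH and hence trans to the tiglate, while the tiglate and enol triflate alkenes are too electron-poor to react.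

**Step 10**
Reactants: 17 (1R,2R,3S,4R,6S)-2-hydroxy-1-methyl-4-{1-[(trifluoromethanesulfonyl)oxy]ethenyl}-7-oxabicyclo[4.1.0]heptan-3-yl (2E)-2-methylbut-2-enoate
Product: 18 (1S,3S,4R,6S)-1-methyl-2-oxo-4-{1-[(trifluoromethanesulfonyl)oxy]ethenyl}-7-oxabicyclo[4.1.0]heptan-3-yl (2E)-2-methylbut-2-enoate
Conditions: Dess–Martin periodinane, NaHCO3, CH2Cl2, 0 °C → rt
Reagents that add atoms: none
Why: Dess–Martin oxidation returns the C3 ketone under neutral conditions that leave the epoxide, the ester and the epimerisable C2 untouched, and removes the temporary C3 stereocentre.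

**Step 11**
Reactants: 18 (1S,3S,4R,6S)-1-methyl-2-oxo-4-{1-[(trifluoromethanesulfonyl)oxy]ethenyl}-7-oxabicyclo[4.1.0]heptan-3-yl (2E)-2-methylbut-2-enoate
Product: 19 (1S,3S,4S,6S)-1-methyl-2-oxo-4-(3-oxopenta-1,4-dien-2-yl)-7-oxabicyclo[4.1.0]heptan-3-yl (2E)-2-methylbut-2-enoate
Conditions: CO (1 atm), Bu3SnCH=CH2, Pd(PPh3)4 (5 mol %), LiCl, THF, 50 °C
Reagents that add atoms: carbon monoxide, [C-]#[O+]; tributyl(vinyl)stannane, C=C[Sn](CCCC)(CCCC)CCCC
Why: Carbonylative Stille coupling of an enol triflate: oxidative addition at C7–OTf, CO insertion to the acylpalladium, transmetalation from the vinylstannane and reductive elimination give the cross-conjugated divinyl ketone under neutral conditions that the epoxy ketone and the ester tolerate.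

**Step 12**
Reactants: 20 2-methylbut-3-en-2-ol
Product: 21 2-methylbut-3-en-2-yl hydroperoxide
Conditions: 50% aq H2O2 (excess), H2SO4 (cat.), 0 °C
Reagents that add atoms: hydrogen peroxide, OO
Why: Acid-catalysed perhydrolysis of a tertiary allylic alcohol (SN1): hydrogen peroxide traps the dimethylallyl cation at its tertiary terminus under kinetic control, favoured by low temperature and short contact time.

**Step 13**
Reactants: 21 2-methylbut-3-en-2-yl hydroperoxide
Product: 22 3-[(2-methoxypropan-2-yl)peroxy]-3-methylbut-1-ene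
Conditions: 2-methoxypropene, PPTS (cat.), CH2Cl2, 0 °C
Reagents that add atoms: 2-methoxypropene, C=C(C)OC
Why: Acid-catalysed addition of the hydroperoxide O–H to the enol ether (monoperoxyketal formation) turns the hydroperoxide into a dialkyl peroxide that no longer oxidises a ruthenium carbene.

**Step 14**
Reactants: 19 (1S,3S,4S,6S)-1-methyl-2-oxo-4-(3-oxopenta-1,4-dien-2-yl)-7-oxabicyclo[4.1.0]heptan-3-yl (2E)-2-methylbut-2-enoate; 22 3-[(2-methoxypropan-2-yl)peroxy]-3-methylbut-1-ene
Product: 23 (1S,3S,4S,6S)-4-{(4E)-6-[(2-methoxypropan-2-yl)peroxy]-6-methyl-3-oxohepta-1,4-dien-2-yl}-1-methyl-2-oxo-7-oxabicyclo[4.1.0]heptan-3-yl (2E)-2-methylbut-2-enoate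
Conditions: Hoveyda–Grubbs II (10 mol %), 22 (4 equiv), CH2Cl2, 40 °C
Reagents that add atoms: none
Why: Olefin cross-metathesis between the vinyl ketone (a slowly homodimerising olefin) and the excess quaternary-allylic olefin (which does not homodimerise) is selective for the cross product, the 1,1-disubstituted C7=C12 and the tiglate alkenes do not take part, and the E-enone results from thermodynamic control.

**Step 15**
Reactants: 23 (1S,3S,4S,6S)-4-{(4E)-6-[(2-methoxypropan-2-yl)peroxy]-6-methyl-3-oxohepta-1,4-dien-2-yl}-1-methyl-2-oxo-7-oxabicyclo[4.1.0]heptan-3-yl (2E)-2-methylbut-2-enoate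
Product: 24 (1S,3S,4S,6S)-4-[(4E)-6-hydroperoxy-6-methyl-3-oxohepta-1,4-dien-2-yl]-1-methyl-2-oxo-7-oxabicyclo[4.1.0]heptan-3-yl (2E)-2-methylbut-2-enoate (CNP0284595.1)
Conditions: AcOH/THF/H2O (4:2:1), rt
Reagents that add atoms: none
Why: Mild aqueous-acid hydrolysis of the monoperoxyketal (deprotection) frees the tertiary hydroperoxide with loss of acetone and methanol, under conditions to which the carbonyl-deactivated epoxide, the enones and the ester should be stable.

**Compound list**

1 | 3-methylfuran | Cc1ccoc1 | starting material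
2 | 2,2,2-trifluoroethyl acrylate | C=CC(=O)OCC(F)(F)F | starting material
3 | 2,2,2-trifluoroethyl (1R,2R,4R)-5-methyl-7-oxabicyclo[2.2.1]hept-5-ene-2-carboxylate (endo ester) | FC(F)(F)COC(=O)[C@@H]1C[C@H]2O[C@@H]1C=C2C | intermediate
4 | (1R,2R,4R)-N-methoxy-N,5-dimethyl-7-oxabicyclo[2.2.1]hept-5-ene-2-carboxamide (Weinreb amide, not isolated) | CON(C)C(=O)[C@@H]1C[C@H]2O[C@@H]1C=C2C | intermediate
5 | 1-[(1R,2R,4R)-5-methyl-7-oxabicyclo[2.2.1]hept-5-en-2-yl]ethan-1-one (endo acetyl) | CC(=O)[C@@H]1C[C@H]2O[C@@H]1C=C2C | intermediate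
6 | potassium 1-[(1R,2R,4R)-5-methyl-7-oxabicyclo[2.2.1]hept-5-en-2-yl]ethen-1-olate (not isolated) | C=C([O-])[C@@H]1C[C@H]2O[C@@H]1C=C2C.[K+] | intermediate
7 | 1-[(1R,2R,4R)-5-methyl-7-oxabicyclo[2.2.1]hept-5-en-2-yl]ethenyl trifluoromethanesulfonate | C=C(OS(=O)(=O)C(F)(F)F)[C@@H]1C[C@H]2O[C@@H]1C=C2C | intermediate
8 | 1-[(1R,2R,4R,5R,6R)-6-boranyl-5-methyl-7-oxabicyclo[2.2.1]heptan-2-yl]ethenyl trifluoromethanesulfonate (exo monoalkylborane, not isolated) | C=C(OS(=O)(=O)C(F)(F)F)[C@@H]1C[C@H]2O[C@@H]1[C@H](B)[C@H]2C | intermediate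
9 | 1-[(1S,2R,4R,5R,6R)-6-hydroxy-5-methyl-7-oxabicyclo[2.2.1]heptan-2-yl]ethenyl trifluoromethanesulfonate (6-exo-OH, 5-endo-CH3) | C=C(OS(=O)(=O)C(F)(F)F)[C@@H]1C[C@H]2O[C@@H]1[C@H](O)[C@H]2C | intermediate
10 | 1-[(1S,2R,4R,5S)-5-methyl-6-oxo-7-oxabicyclo[2.2.1]heptan-2-yl]ethenyl trifluoromethanesulfonate | C=C(OS(=O)(=O)C(F)(F)F)[C@@H]1C[C@H]2O[C@@H]1C(=O)[C@H]2C | intermediate
11 | 1-[(1S,2R,4R)-5-methyl-6-[(trimethylsilyl)oxy]-7-oxabicyclo[2.2.1]hept-5-en-2-yl]ethenyl trifluoromethanesulfonate (silyl enol ether, not isolated) | C=C(OS(=O)(=O)C(F)(F)F)[C@@H]1C[C@H]2O[C@@H]1C(O[Si](C)(C)C)=C2C | intermediate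
12 | 1-[(1R,6S)-4-methyl-5-oxo-6-[(trimethylsilyl)oxy]cyclohex-3-en-1-yl]ethenyl trifluoromethanesulfonate (TMS ether, not isolated) | C=C(OS(=O)(=O)C(F)(F)F)[C@@H]1CC=C(C)C(=O)[C@H]1O[Si](C)(C)C | intermediate
13 | 1-[(1R,6S)-6-hydroxy-4-methyl-5-oxocyclohex-3-en-1-yl]ethenyl trifluoromethanesulfonate | C=C(OS(=O)(=O)C(F)(F)F)[C@@H]1CC=C(C)C(=O)[C@H]1O | intermediate
14 | tigloyl chloride, (2E)-2-methylbut-2-enoyl chloride | C/C=C(\C)C(Cl)=O | starting material
15 | (1S,6R)-3-methyl-2-oxo-6-{1-[(trifluoromethanesulfonyl)oxy]ethenyl}cyclohex-3-en-1-yl (2E)-2-methylbut-2-enoate | C=C(OS(=O)(=O)C(F)(F)F)[C@@H]1CC=C(C)C(=O)[C@H]1OC(=O)/C(C)=C/C | intermediate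
16 | (1S,2S,6R)-2-hydroxy-3-methyl-6-{1-[(trifluoromethanesulfonyl)oxy]ethenyl}cyclohex-3-en-1-yl (2E)-2-methylbut-2-enoate | C=C(OS(=O)(=O)C(F)(F)F)[C@@H]1CC=C(C)[C@H](O)[C@H]1OC(=O)/C(C)=C/C | intermediate
17 | (1R,2R,3S,4R,6S)-2-hydroxy-1-methyl-4-{1-[(trifluoromethanesulfonyl)oxy]ethenyl}-7-oxabicyclo[4.1.0]heptan-3-yl (2E)-2-methylbut-2-enoate | C=C(OS(=O)(=O)C(F)(F)F)[C@@H]1C[C@@H]2O[C@]2(C)[C@H](O)[C@H]1OC(=O)/C(C)=C/C | intermediate
18 | (1S,3S,4R,6S)-1-methyl-2-oxo-4-{1-[(trifluoromethanesulfonyl)oxy]ethenyl}-7-oxabicyclo[4.1.0]heptan-3-yl (2E)-2-methylbut-2-enoate | C=C(OS(=O)(=O)C(F)(F)F)[C@@H]1C[C@@H]2O[C@]2(C)C(=O)[C@H]1OC(=O)/C(C)=C/C | intermediate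
19 | (1S,3S,4S,6S)-1-methyl-2-oxo-4-(3-oxopenta-1,4-dien-2-yl)-7-oxabicyclo[4.1.0]heptan-3-yl (2E)-2-methylbut-2-enoate | C=CC(=O)C(=C)[C@@H]1C[C@@H]2O[C@]2(C)C(=O)[C@H]1OC(=O)/C(C)=C/C | intermediate
20 | 2-methylbut-3-en-2-ol | C=CC(C)(C)O | starting material
21 | 2-methylbut-3-en-2-yl hydroperoxide | C=CC(C)(C)OO | intermediate
22 | 3-[(2-methoxypropan-2-yl)peroxy]-3-methylbut-1-ene | C=CC(C)(C)OOC(C)(C)OC | intermediate
23 | (1S,3S,4S,6S)-4-{(4E)-6-[(2-methoxypropan-2-yl)peroxy]-6-methyl-3-oxohepta-1,4-dien-2-yl}-1-methyl-2-oxo-7-oxabicyclo[4.1.0]heptan-3-yl (2E)-2-methylbut-2-enoate | COC(C)(C)OOC(C)(C)/C=C/C(=O)C(=C)[C@@H]1C[C@@H]2O[C@]2(C)C(=O)[C@H]1OC(=O)/C(C)=C/C | intermediate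
24 | (1S,3S,4S,6S)-4-[(4E)-6-hydroperoxy-6-methyl-3-oxohepta-1,4-dien-2-yl]-1-methyl-2-oxo-7-oxabicyclo[4.1.0]heptan-3-yl (2E)-2-methylbut-2-enoate | C=C(C(=O)/C=C/C(C)(C)OO)[C@@H]1C[C@@H]2O[C@]2(C)C(=O)[C@H]1OC(=O)/C(C)=C/C | target

**Step count**

Total: 15 steps. Longest linear sequence: 13 steps (steps 1–11, 14, 15); steps 12 and 13 prepare the metathesis partner.

**Steps most likely to fail**

Step 14 (cross-metathesis). Productive turnover at the quaternary allylic olefin may be too slow, so that the ruthenium carbene is lost to the peroxide or the vinyl ketone self-couples or oligomerises. The fallback sets out from 18 and makes the C11–O bond last by photo-oxygenation instead of carrying a peroxide through metathesis. The carbonylative coupling of step 11 is run with tributyl(3-methylbut-2-en-1-yl)stannane in place of the vinylstannane, which should give the β,γ-unsaturated prenyl ketone F1. A Schenck ene reaction (O2, tetraphenylporphyrin, visible light, CH2Cl2, 0 °C) on its only electron-rich alkene would then remove a C9 hydrogen, move the double bond to C9=C10 (E) and place OOH on C11. This comes back to the route at 24. The isomeric secondary hydroperoxide from methyl-hydrogen abstraction would be removed by chromatography.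

Step 1 (cycloaddition). Cycloreversion and re-addition may erode endo and facial selectivity, or the strong Lewis acid may divert the furan into conjugate (Friedel–Crafts) alkylation at C2. The fallback sets out from 1 and changes the activation mode to two-point binding. Commercial 3-acryloyl-1,3-oxazolidin-2-one would be used as dienophile under a cationic copper(II) bis(oxazoline) catalyst (CH2Cl2, −78 °C), giving the endo imide adduct F2. Treatment with MeNH(OMe)·HCl/AlMe3 (CH2Cl2, 0 °C) would convert it into Weinreb amide 4, where the route is rejoined (MeMgBr as in the second stage of step 2).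

Step 8 (reduction). The tigloyl group may shift to the new C3 alkoxide, or hydride may be delivered to the wrong face. The fallback sets out from 10 and defers the tiglate until C3 is a ketone again. Bridge opening with TBSOTf/Et3N, keeping the silyl group, would give the silyl ether F3. Luche reduction would give the allylic alcohol F4, which has no acyl group to migrate. mCPBA would give the epoxy alcohol F5 and Dess–Martin oxidation the epoxy ketone F6. HF·pyridine would free the α-ketol F7, and acylation with 14 as in step 7 comes back to the route at 18.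

**Further compounds**

F1 | step 14 | (1S,3S,4S,6S)-1-methyl-4-(6-methyl-3-oxohepta-1,5-dien-2-yl)-2-oxo-7-oxabicyclo[4.1.0]heptan-3-yl (2E)-2-methylbut-2-enoate | CC(C)=CCC(=O)C(=C)[C@@H]1C[C@@H]2O[C@]2(C)C(=O)[C@H]1OC(=O)/C(C)=C/C
F2 | step 1 | 3-[(1R,2R,4R)-5-methyl-7-oxabicyclo[2.2.1]hept-5-ene-2-carbonyl]-1,3-oxazolidin-2-one | O=C1OCCN1C(=O)[C@@H]1C[C@H]2O[C@@H]1C=C2C
F3 | step 8 | 1-[(1R,6S)-6-[(tert-butyldimethylsilyl)oxy]-4-methyl-5-oxocyclohex-3-en-1-yl]ethenyl trifluoromethanesulfonate | C=C(OS(=O)(=O)C(F)(F)F)[C@@H]1CC=C(C)C(=O)[C@H]1O[Si](C)(C)C(C)(C)C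
F4 | step 8 | 1-[(1R,5S,6S)-6-[(tert-butyldimethylsilyl)oxy]-5-hydroxy-4-methylcyclohex-3-en-1-yl]ethenyl trifluoromethanesulfonate | C=C(OS(=O)(=O)C(F)(F)F)[C@@H]1CC=C(C)[C@H](O)[C@H]1O[Si](C)(C)C(C)(C)C
F5 | step 8 | 1-[(1S,3R,4S,5R,6R)-4-[(tert-butyldimethylsilyl)oxy]-5-hydroxy-6-methyl-7-oxabicyclo[4.1.0]heptan-3-yl]ethenyl trifluoromethanesulfonate | C=C(OS(=O)(=O)C(F)(F)F)[C@@H]1C[C@@H]2O[C@]2(C)[C@H](O)[C@H]1O[Si](C)(C)C(C)(C)C
F6 | step 8 | 1-[(1S,3R,4S,6S)-4-[(tert-butyldimethylsilyl)oxy]-6-methyl-5-oxo-7-oxabicyclo[4.1.0]heptan-3-yl]ethenyl trifluoromethanesulfonate | C=C(OS(=O)(=O)C(F)(F)F)[C@@H]1C[C@@H]2O[C@]2(C)C(=O)[C@H]1O[Si](C)(C)C(C)(C)C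
F7 | step 8 | 1-[(1S,3R,4S,6S)-4-hydroxy-6-methyl-5-oxo-7-oxabicyclo[4.1.0]heptan-3-yl]ethenyl trifluoromethanesulfonate | C=C(OS(=O)(=O)C(F)(F)F)[C@@H]1C[C@@H]2O[C@]2(C)C(=O)[C@H]1O
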